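**Plan**

- Numbering: 3,7-dioxabicyclo[3.3.0]octane core. Ring A is C1–C2–O3–C4–C5, and C2 carries the 4-hydroxy-3,5-dimethoxyphenyl ring. Ring B is C5–C6–O7–C8–C1, and C6 carries the 3,4,5-trimethoxyphenyl ring.
- Retrosynthesis: cut aryl–C2 (gives 2,6-dimethoxyphenol and a bicyclic lactol), then C2–O3 (lactol = C2 aldehyde + C4 hydroxyl, the aldehyde coming from a vinyl group), then C6–O7 (benzylic cation etherification), then C5–C6 (aldol), then C1–vinyl (conjugate addition to furan-2(5H)-one).
- Forward: furanone → (R)-4-vinyl lactone → trans aldol → triol → ring B → vinyl cleavage closes ring A as the lactol → arylation at C2 gives the target directly. Six steps, no protecting group.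
- Enabling feature: C2 is an acetal-level carbon between O3 and C1 of ring A, so it ionises to an oxocarbenium ion whose concave face is covered by C8 of the cis-fused ring B. 2,6-Dimethoxyphenol offers one free position para to OH, with both ortho positions blocked by OMe.
- Stereochemistry: C1 from the rhodium/(R)-BINAP vinyl transfer; C5 by 1,2-induction in the aldol (trans to vinyl); C6 by reversible cationic ring closure (aryl trans to CH2OH); C2 by convex-face attack in the key step.

Key step: step 6

Remark: where a SMILES below leaves one carbon without a descriptor (the aldol carbinol and its reduction product, the glycol, the lactol carbon), both epimers are meant; each such center is erased later in the route.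

**Route**

Step 1
Reactants: 1 furan-2(5H)-one; 2 potassium vinyltrifluoroborate
Product: 3 (R)-4-vinyldihydrofuran-2(3H)-one
Conditions: [Rh(cod)2]PF6 (3 mol %), (R)-BINAP (3.3 mol %), toluene/H2O 4:1, 100 °C
Reagents that add atoms: none
Why: Rhodium-catalysed asymmetric conjugate addition of an organoboron reagent (Hayashi–Miyaura reaction): the vinyl group passes from boron to the rhodium–BINAP complex, inserts the butenolide C=C bond on one enantioface and the rhodium enolate is protonated by water, so the ligand sets C1 of the target, (R)-BINAP being expected to give the (R)-lactone by analogy with the sense of aryl transfer to cyclic enones and unsaturated lactones (to be confirmed by the sign of rotation of 3).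

Step 2
Reactants: 3 (R)-4-vinyldihydrofuran-2(3H)-one; 4 3,4,5-trimethoxybenzaldehyde
Product: 6 (3R,4S)-3-[hydroxy(3,4,5-trimethoxyphenyl)methyl]-4-vinyldihydrofuran-2(3H)-one (both carbinol epimers), via lithium lactone enolate 5 (not isolated)
Conditions: LiN(iPr)2 (1.05 equiv), THF, −78 °C; then 4, −78 °C; AcOH quench at −78 °C
Reagents that add atoms: none
Why: Lithium enolate aldol addition: the aldehyde approaches enolate 5 on the face anti to the C4 vinyl group, which should set C3 trans to C4 (C5 and C1 of the target), while the carbinol carbon forms without control and is erased in step 4.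

Step 3
Reactants: 6 (3R,4S)-3-[hydroxy(3,4,5-trimethoxyphenyl)methyl]-4-vinyldihydrofuran-2(3H)-one
Product: 7 (2S,3S)-2-ethenyl-3-[hydroxy(3,4,5-trimethoxyphenyl)methyl]butane-1,4-diol (both carbinol epimers)
Conditions: LiAlH4, THF, 0 °C; work-up with H2O and aqueous NaOH
Reagents that add atoms: none
Why: LiAlH4 reduction of the lactone to the 1,4-diol, which leaves the vinyl group and the two ring stereocenters untouched, the low temperature being meant to outrun retro-aldol cleavage of the aluminium aldolate.

Step 4
Reactants: 7 (2S,3S)-2-ethenyl-3-[hydroxy(3,4,5-trimethoxyphenyl)methyl]butane-1,4-diol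
Product: 9 [(2R,3S,4S)-2-(3,4,5-trimethoxyphenyl)-4-vinyltetrahydrofuran-3-yl]methanol, via benzylic cation 8 (not isolated)
Conditions: BF3·OEt2 (1.1 equiv), CH2Cl2 (0.02 M), −20 → 0 °C
Reagents that add atoms: none
Why: SN1 cyclodehydration (cationic etherification): BF3 ionises the benzylic alcohol to the planar cation 8, which the C8 hydroxyl captures to close the five-membered ring B (the C4 hydroxyl could only give an oxetane), and the aryl group should end trans to the neighbouring CH2OH because the all-cis ring is strained and the closure is reversible, so both epimers of 7 converge on 9 and C6 is set under substrate control.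

Step 5
Reactants: 9 [(2R,3S,4S)-2-(3,4,5-trimethoxyphenyl)-4-vinyltetrahydrofuran-3-yl]methanol
Product: 12 (1S,5S,6R)-6-(3,4,5-trimethoxyphenyl)-3,7-dioxabicyclo[3.3.0]octan-2-ol (lactol, both anomers), via vicinal diol 10 (not isolated), via hydroxy aldehyde 11 (not isolated)
Conditions: OsO4 (2 mol %), NaIO4 (3 equiv), 2,6-lutidine, dioxane/H2O 3:1, rt
Reagents that add atoms: osmium tetroxide, O=[Os](=O)(=O)=O (catalytic carrier of the oxygen); sodium periodate, [Na+].[O-]I(=O)(=O)=O (stoichiometric oxygen source)
Why: Lemieux–Johnson oxidative cleavage (OsO4 dihydroxylation, then periodate glycol cleavage) turns the vinyl group into the C2 aldehyde 11, which the cis CH2OH group traps at once as the cis-fused lactol, the only ring fusion this 5,5-system allows, so the enolisable C1 center is held in place.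

Step 6
Reactants: 12 (1S,5S,6R)-6-(3,4,5-trimethoxyphenyl)-3,7-dioxabicyclo[3.3.0]octan-2-ol; 13 2,6-dimethoxyphenol
Product: 15 4-[(1S,2R,5S,6R)-6-(3,4,5-trimethoxyphenyl)-3,7-dioxabicyclo[3.3.0]octan-2-yl]-2,6-dimethoxyphenol (target), via bicyclic oxocarbenium ion 14 (not isolated)
Conditions: 13 (2 equiv), Amberlyst-15 (H+ form), 4 Å molecular sieves, MeCN, 0 °C → rt; filter and add Et3N as soon as 12 is consumed
Reagents that add atoms: none
Why: The sulfonic acid resin ionises the lactol C2–OH bond of 12 to the ring A oxocarbenium ion 14 (C2=O3+), which is attacked by the carbon para to the hydroxyl of 13 in a Friedel–Crafts (electrophilic aromatic) substitution, and rearomatisation gives 15 with loss of water only. The closest known reaction type is the acid-mediated C-arylation of lactols and glycosyl donors with phenols (aryl C-glycoside synthesis), including lactols of the furofuran series. No ring is closed: ring A stays intact throughout, since the leaving group is the exocyclic hydroxyl. The new C2 stereocenter is controlled by the cis-fused bicycle: C8 of ring B covers the concave face of 14, so the arene should add to the convex face, syn to H1, and the aryl group should end exo (2R), as in the target. The step needs regioselectivity for the para position, secured by the free OH as the strongest director with both of its ortho positions blocked by methoxy groups and by the reversibility of any O-arylation, and it needs kinetic control, because the new 4-hydroxybenzylic C2–O3 bond can re-ionise and then epimerise or take up a second arene; low temperature, a modest excess of 13 and removal of the resin at full conversion guard against this. The C6–O7 bond should be spared because the 3,4,5-trimethoxyphenyl group stabilises a cation less well (its para methoxy group is twisted out of conjugation), and C1 cannot be lost since a deprotonated 14 can only return to the cis-fused ring.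

**Compound list**

1 | furan-2(5H)-one | O=C1OCC=C1 | starting material
2 | potassium vinyltrifluoroborate | [K+].C=C[B-](F)(F)F | starting material
3 | (R)-4-vinyldihydrofuran-2(3H)-one | O=C1OC[C@@H](C=C)C1 | intermediate
4 | 3,4,5-trimethoxybenzaldehyde | COc1cc(C=O)cc(OC)c1OC | starting material
5 | lithium (S)-4-vinyl-4,5-dihydrofuran-2-olate (lithium enolate of 3) | [Li+].[O-]C1=C[C@H](C=C)CO1 | intermediate
6 | (3R,4S)-3-[hydroxy(3,4,5-trimethoxyphenyl)methyl]-4-vinyldihydrofuran-2(3H)-one | O=C1OC[C@@H](C=C)[C@@H]1C(O)c1cc(OC)c(OC)c(OC)c1 | intermediate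
7 | (2S,3S)-2-ethenyl-3-[hydroxy(3,4,5-trimethoxyphenyl)methyl]butane-1,4-diol | OC[C@@H](C(O)c1cc(OC)c(OC)c(OC)c1)[C@H](C=C)CO | intermediate
8 | (2S,3S)-1,4-dihydroxy-3-vinyl-2-(hydroxymethyl... written as benzylic cation of 7: (3,4,5-trimethoxyphenyl)methylium carrying the (2S,3S)-diol chain | OC[C@@H]([CH+]c1cc(OC)c(OC)c(OC)c1)[C@H](C=C)CO | intermediate
9 | [(2R,3S,4S)-2-(3,4,5-trimethoxyphenyl)-4-vinyltetrahydrofuran-3-yl]methanol | OC[C@@H]1[C@H](C=C)CO[C@H]1c1cc(OC)c(OC)c(OC)c1 | intermediate
10 | 1-[(3S,4S,5R)-4-(hydroxymethyl)-5-(3,4,5-trimethoxyphenyl)oxolan-3-yl]ethane-1,2-diol | OC[C@@H]1[C@H](C(O)CO)CO[C@H]1c1cc(OC)c(OC)c(OC)c1 | intermediate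
11 | (3S,4S,5R)-4-(hydroxymethyl)-5-(3,4,5-trimethoxyphenyl)oxolane-3-carbaldehyde | OC[C@@H]1[C@H](C=O)CO[C@H]1c1cc(OC)c(OC)c(OC)c1 | intermediate
12 | (1S,5S,6R)-6-(3,4,5-trimethoxyphenyl)-3,7-dioxabicyclo[3.3.0]octan-2-ol | OC1OC[C@@H]2[C@H]1CO[C@H]2c1cc(OC)c(OC)c(OC)c1 | intermediate
13 | 2,6-dimethoxyphenol | COc1cccc(OC)c1O | starting material
14 | (1S,5S,6R)-6-(3,4,5-trimethoxyphenyl)-3,7-dioxabicyclo[3.3.0]oct-2-en-3-ium (oxocarbenium ion, C2=O3+) | C1=[O+]C[C@@H]2[C@H]1CO[C@H]2c1cc(OC)c(OC)c(OC)c1 | intermediate
15 | 4-[(1S,2R,5S,6R)-6-(3,4,5-trimethoxyphenyl)-3,7-dioxabicyclo[3.3.0]octan-2-yl]-2,6-dimethoxyphenol | COc1cc([C@@H]2OC[C@@H]3[C@H]2CO[C@H]3c2cc(OC)c(OC)c(OC)c2)cc(OC)c1O | target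

**Totals**

Total step count: 6.
Longest linear sequence: 6 steps (1 → 15).

**Steps most likely to fail**

Step 6. The arene may react at the position ortho to a methoxy group instead of para to the hydroxyl, or stop at the O-aryl acetal. The exo selectivity may erode through re-ionisation of the new benzylic C2–O3 bond, and the ring-opened cation may take up a second phenol. The fallback replaces the acid-mediated arylation by an ipso-defined, non-acidic coupling. It sets out from 12 and comes back to the route at 15. Lactol 12 with benzenesulfinic acid and CaCl2 in CH2Cl2 should give (1S,5S,6R)-2-(phenylsulfonyl)-6-(3,4,5-trimethoxyphenyl)-3,7-dioxabicyclo[3.3.0]octane F1. Commercial 4-bromo-2,6-dimethoxyphenol with TBSCl and imidazole in DMF should give (4-bromo-2,6-dimethoxyphenoxy)(tert-butyl)dimethylsilane F2. Bromine–lithium exchange (n-BuLi, THF, −78 °C) followed by ZnBr2 should give [4-(tert-butyldimethylsilyloxy)-3,5-dimethoxyphenyl]zinc bromide F3. Coupling of F1 with F3 in THF at 0 °C to rt is a known substitution of 2-benzenesulfonyl cyclic ethers by arylzinc reagents: zinc-assisted loss of sulfinate and aryl transfer to the convex face should give the silyl ether of the target, tert-butyl{2,6-dimethoxy-4-[(1S,2R,5S,6R)-6-(3,4,5-trimethoxyphenyl)-3,7-dioxabicyclo[3.3.0]octan-2-yl]phenoxy}dimethylsilane F4. Tetrabutylammonium fluoride in THF then frees 15.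

Step 1. The vinyl reagent may be lost by protodeboronation, the butenolide may ring-open, isomerise or oligomerise at the temperature needed, and the enantioface selection may be incomplete. The fallback replaces catalysis by an auxiliary-controlled alkylation. It replaces both 1 and 2, so it sets out from no numbered compound but from commercial (R)-4-benzyl-2-oxazolidinone and but-3-enoic acid, and it comes back to the route at 3. Acylation through the pivaloyl mixed anhydride (PivCl, Et3N, LiCl, THF) should give (R)-4-benzyl-3-(but-3-enoyl)-1,3-oxazolidin-2-one F5. Evans alkylation (NaN(SiMe3)2, THF, −78 °C, tert-butyl bromoacetate) should take place at the α-carbon of the chelated dienolate anti to the benzyl group and give tert-butyl (3R)-3-{[(4R)-4-benzyl-2-oxo-1,3-oxazolidin-3-yl]carbonyl}pent-4-enoate F6. LiBH4 in wet THF at 0 °C should remove the auxiliary reductively and give tert-butyl (3R)-3-(hydroxymethyl)pent-4-enoate F7. CF3CO2H in CH2Cl2 should cleave the tert-butyl ester and lactonise to 3.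

Step 4. Ionisation of the trimethoxybenzylic alcohol may be slow. Once formed, the cation may be captured by the vinyl group or by a second molecule, may lose a proton to a styrene or formaldehyde from the 1,3-diol unit, and the trans selectivity may be incomplete. The fallback generates the same cation by C–H oxidation under neutral conditions and avoids the aldolate altogether. It sets out from 3 and comes back to the route at 9. Enolate 5 (LiN(iPr)2, THF, −78 °C) with commercial 5-(bromomethyl)-1,2,3-trimethoxybenzene should alkylate anti to the vinyl group and give (3S,4S)-3-(3,4,5-trimethoxybenzyl)-4-vinyldihydrofuran-2(3H)-one F8. LiAlH4 in THF should give (2S,3S)-2-ethenyl-3-(3,4,5-trimethoxybenzyl)butane-1,4-diol F9. DDQ (1.2 equiv) in CH2Cl2 at rt should abstract the benzylic hydride, and the ion pair 8 should be captured by the C8 hydroxyl. This is a known oxidative cyclisation of 4-arylbutanols to 2-aryltetrahydrofurans and should give 9.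

Further compounds
F1 | step 6 | (1S,5S,6R)-2-(phenylsulfonyl)-6-(3,4,5-trimethoxyphenyl)-3,7-dioxabicyclo[3.3.0]octane | O=S(=O)(c1ccccc1)C1OC[C@@H]2[C@H]1CO[C@H]2c1cc(OC)c(OC)c(OC)c1
F2 | step 6 | (4-bromo-2,6-dimethoxyphenoxy)(tert-butyl)dimethylsilane | COc1cc(Br)cc(OC)c1O[Si](C)(C)C(C)(C)C
F3 | step 6 | [4-(tert-butyldimethylsilyloxy)-3,5-dimethoxyphenyl]zinc bromide | COc1cc([Zn]Br)cc(OC)c1O[Si](C)(C)C(C)(C)C
F4 | step 6 | tert-butyl{2,6-dimethoxy-4-[(1S,2R,5S,6R)-6-(3,4,5-trimethoxyphenyl)-3,7-dioxabicyclo[3.3.0]octan-2-yl]phenoxy}dimethylsilane | COc1cc([C@@H]2OC[C@@H]3[C@H]2CO[C@H]3c2cc(OC)c(OC)c(OC)c2)cc(OC)c1O[Si](C)(C)C(C)(C)C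
F5 | step 1 | (R)-4-benzyl-3-(but-3-enoyl)-1,3-oxazolidin-2-one | C=CCC(=O)N1[C@H](Cc2ccccc2)COC1=O
F6 | step 1 | tert-butyl (3R)-3-{[(4R)-4-benzyl-2-oxo-1,3-oxazolidin-3-yl]carbonyl}pent-4-enoate | C=C[C@@H](CC(=O)OC(C)(C)C)C(=O)N1[C@H](Cc2ccccc2)COC1=O
F7 | step 1 | tert-butyl (3R)-3-(hydroxymethyl)pent-4-enoate | C=C[C@@H](CC(=O)OC(C)(C)C)CO
F8 | step 4 | (3S,4S)-3-(3,4,5-trimethoxybenzyl)-4-vinyldihydrofuran-2(3H)-one | O=C1OC[C@@H](C=C)[C@@H]1Cc1cc(OC)c(OC)c(OC)c1
F9 | step 4 | (2S,3S)-2-ethenyl-3-(3,4,5-trimethoxybenzyl)butane-1,4-diol | OC[C@@H](Cc1cc(OC)c(OC)c(OC)c1)[C@H](C=C)CO
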